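**Assumption:** I take the SMILES literally, so the target is 5,8-dihydroxy-6-(3-hydroxy-3-methylbutyl)-3-(7-hydroxy-2,2-dimethyl-2H-chromen-6-yl)-4H-chromen-4-one. It has no stereocentres (achiral), so no stereocontrol is needed. The route is designed on paper and has not been run.

## Retrosynthetic overview

1. The last bond is the isoflavone C3–C1′ bond, made by Suzuki–Miyaura coupling of a 3-iodochromone (A/C rings) with a chromenyl boronate (B/D rings); silyl ethers are removed with fluoride at the end, so the 5-OH/tertiary alcohol pair and the chromene never see acid.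
2. The pyranone C ring comes from an o-hydroxyaryl enaminone by I2 cyclisation. The side chain is installed before that by Sonogashira coupling and hydrogenation, so H2 never meets the chromene.
3. The A-ring 2,3,6-trioxygenation comes from Elbs oxidation of symmetric 2′,6′-dihydroxyacetophenone. The two ortho OH groups are told apart by a sterically controlled bis-silylation, and the remaining free OH directs iodination to its para position.
4. The dimethylpyran D ring is built first on the B side by condensing 4-bromoresorcinol with prenal, then borylation.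
5. Ring order: D (on B), then C (on A), then the biaryl bond.

## Route

**Step 1**
Reactants: 1, 1-(2,6-dihydroxyphenyl)ethan-1-one (2′,6′-dihydroxyacetophenone)
Product: 2, 1-(2,3,6-trihydroxyphenyl)ethan-1-one
Conditions: K2S2O8, 2 M aq NaOH, 0 °C → rt, 24 h; then HCl, Na2SO3, 90 °C
Reagents that add atoms: potassium peroxodisulfate, [K+].[K+].[O-]S(=O)(=O)OOS(=O)(=O)[O-]
Why: Elbs persulfate oxidation hydroxylates para to a phenoxide; the two available positions (C3, C5) are equivalent by symmetry, so one product forms.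

**Step 2**
Reactants: 2
Product: 3, 1-{2-hydroxy-3,6-bis[(triisopropylsilyl)oxy]phenyl}ethan-1-one
Conditions: TIPSCl (2.2 equiv), imidazole, cat. DMAP, DMF, 0 °C → rt, N2
Reagents that add atoms: triisopropylsilyl chloride, CC(C)[Si](Cl)(C(C)C)C(C)C
Why: Regioselective silylation: the unchelated 3-OH reacts first, then the 6-OH (flanked only by acetyl and H); the 2-OH, chelated to C=O and wedged between acetyl and OTIPS, stays free.

**Step 3**
Reactants: 3
Product: 4, 1-{2-hydroxy-5-iodo-3,6-bis[(triisopropylsilyl)oxy]phenyl}ethan-1-one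
Conditions: NIS (1.05 equiv), cat. TFA, MeCN, 0 °C → rt, dark
Reagents that add atoms: N-iodosuccinimide, O=C1CCC(=O)N1I
Why: Electrophilic aromatic iodination goes para to the free OH and ortho to OTIPS (C5); C4 is para to the acetyl and deactivated.

**Step 4**
Reactants: 4; 5, 2-methylbut-3-yn-2-ol
Product: 6, 1-{2-hydroxy-5-(3-hydroxy-3-methylbut-1-yn-1-yl)-3,6-bis[(triisopropylsilyl)oxy]phenyl}ethan-1-one
Conditions: Pd(PPh3)2Cl2 (3 mol%), CuI (5 mol%), Et3N/THF, 50 °C
Reagents that add atoms: none (5 is a numbered reactant)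
Why: Sonogashira coupling of the aryl iodide; the oxygen ortho to the alkyne is silylated, so no benzofuran can form, and the anhydrous amine base leaves the TIPS ethers intact.

**Step 5**
Reactants: 6
Product: 7, 1-{2-hydroxy-5-(3-hydroxy-3-methylbutyl)-3,6-bis[(triisopropylsilyl)oxy]phenyl}ethan-1-one
Conditions: H2 (1 atm), 10% Pd/C, EtOAc, rt
Reagents that add atoms: none (H2 only)
Why: Catalytic hydrogenation of the alkyne to the saturated chain; the chelated aryl ketone and silyl ethers are inert, and no chromene is present yet.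

**Step 6**
Reactants: 7
Product: 8, (E)-3-(dimethylamino)-1-{2-hydroxy-5-(3-hydroxy-3-methylbutyl)-3,6-bis[(triisopropylsilyl)oxy]phenyl}prop-2-en-1-one
Conditions: DMF-DMA (3 equiv), toluene, 90 °C
Reagents that add atoms: N,N-dimethylformamide dimethyl acetal, COC(OC)N(C)C
Why: Enaminone formation by condensation of the acetyl CH3 with the amide acetal; the chelated phenol and the tertiary alcohol are not methylated, and TIPS (unlike TBS) tolerates the methoxide generated.

**Step 7**
Reactants: 8
Product: 9, 6-(3-hydroxy-3-methylbutyl)-3-iodo-5,8-bis[(triisopropylsilyl)oxy]-4H-chromen-4-one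
Conditions: I2 (1.5 equiv), pyridine, CHCl3, rt; Na2S2O3 work-up
Reagents that add atoms: iodine, II
Why: Gammill iodocyclisation (α-iodination, then 6-endo attack of the phenol and loss of Me2NH); only the 2-OH is free, so the ring can close only toward what becomes C8-OTIPS.

**Step 8**
Reactants: 10, 4-bromobenzene-1,3-diol (4-bromoresorcinol); 11, 3-methylbut-2-enal (prenal)
Product: 12, 6-bromo-2,2-dimethyl-2H-chromen-7-ol
Conditions: ethylenediamine diacetate (20 mol%), toluene, reflux (Dean–Stark); 11 (1.1 equiv)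
Reagents that add atoms: none (both are numbered reactants)
Why: Knoevenagel-type C-alkylation then oxa-6π electrocyclisation (formal [3+3] chromenylation); attack is expected at C6 of the resorcinol (para to one OH, ortho to the other, as in Pechmann reactions of 4-haloresorcinols), giving the linear chromene.

**Step 9**
Reactants: 12
Product: 13, [(6-bromo-2,2-dimethyl-2H-chromen-7-yl)oxy](tert-butyl)dimethylsilane
Conditions: TBSCl, imidazole, DMF, rt
Reagents that add atoms: tert-butyldimethylsilyl chloride, CC(C)(C)[Si](C)(C)Cl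
Why: Standard phenol silylation, so the borylation and coupling are not run on a free o-bromophenol.

**Step 10**
Reactants: 13
Product: 14, tert-butyl{[2,2-dimethyl-6-(4,4,5,5-tetramethyl-1,3,2-dioxaborolan-2-yl)-2H-chromen-7-yl]oxy}dimethylsilane
Conditions: B2pin2 (1.3 equiv), Pd(dppf)Cl2 (5 mol%), KOAc, 1,4-dioxane, 90 °C
Reagents that add atoms: bis(pinacolato)diboron, CC1(C)OB(B2OC(C)(C)C(C)(C)O2)OC1(C)C
Why: Miyaura borylation; Pd is used instead of Br/Li exchange because an o-lithioaryl silyl ether would undergo retro-Brook silyl migration.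

**Step 11**
Reactants: 9; 14 (1.3 equiv)
Product: 15, 3-{7-[(tert-butyldimethylsilyl)oxy]-2,2-dimethyl-2H-chromen-6-yl}-6-(3-hydroxy-3-methylbutyl)-5,8-bis[(triisopropylsilyl)oxy]-4H-chromen-4-one
Conditions: Pd(dppf)Cl2 (5 mol%), 2 M aq Na2CO3, DME, 80 °C, Ar
Reagents that add atoms: none
Why: Suzuki–Miyaura coupling at the activated C3–I of the chromone; any partly desilylated product is carried into step 12 and converges on the target.

**Step 12**
Reactants: 15
Product: 16, target
Conditions: TBAF/AcOH (1:1, 4 equiv), THF, 0 °C → rt, Ar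
Reagents that add atoms: none
Why: Fluoride desilylation of all three aryl silyl ethers under buffered, non-acidic conditions, so the tertiary alcohol cannot cyclise onto the 5-OH, the chromene is untouched, and the hydroquinone is not air-oxidised.

## Compound list

1 | 1-(2,6-dihydroxyphenyl)ethan-1-one | CC(=O)c1c(O)cccc1O | starting material
2 | 1-(2,3,6-trihydroxyphenyl)ethan-1-one | CC(=O)c1c(O)ccc(O)c1O | intermediate
3 | 1-{2-hydroxy-3,6-bis[(triisopropylsilyl)oxy]phenyl}ethan-1-one | CC(=O)c1c(O[Si](C(C)C)(C(C)C)C(C)C)ccc(O[Si](C(C)C)(C(C)C)C(C)C)c1O | intermediate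
4 | 1-{2-hydroxy-5-iodo-3,6-bis[(triisopropylsilyl)oxy]phenyl}ethan-1-one | CC(=O)c1c(O[Si](C(C)C)(C(C)C)C(C)C)c(I)cc(O[Si](C(C)C)(C(C)C)C(C)C)c1O | intermediate
5 | 2-methylbut-3-yn-2-ol | C#CC(C)(C)O | starting material
6 | 1-{2-hydroxy-5-(3-hydroxy-3-methylbut-1-yn-1-yl)-3,6-bis[(triisopropylsilyl)oxy]phenyl}ethan-1-one | CC(=O)c1c(O[Si](C(C)C)(C(C)C)C(C)C)c(C#CC(C)(C)O)cc(O[Si](C(C)C)(C(C)C)C(C)C)c1O | intermediate
7 | 1-{2-hydroxy-5-(3-hydroxy-3-methylbutyl)-3,6-bis[(triisopropylsilyl)oxy]phenyl}ethan-1-one | CC(=O)c1c(O[Si](C(C)C)(C(C)C)C(C)C)c(CCC(C)(C)O)cc(O[Si](C(C)C)(C(C)C)C(C)C)c1O | intermediate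
8 | (E)-3-(dimethylamino)-1-{2-hydroxy-5-(3-hydroxy-3-methylbutyl)-3,6-bis[(triisopropylsilyl)oxy]phenyl}prop-2-en-1-one | CN(C)/C=C/C(=O)c1c(O[Si](C(C)C)(C(C)C)C(C)C)c(CCC(C)(C)O)cc(O[Si](C(C)C)(C(C)C)C(C)C)c1O | intermediate
9 | 6-(3-hydroxy-3-methylbutyl)-3-iodo-5,8-bis[(triisopropylsilyl)oxy]-4H-chromen-4-one | O=c1c(I)coc2c(O[Si](C(C)C)(C(C)C)C(C)C)cc(CCC(C)(C)O)c(O[Si](C(C)C)(C(C)C)C(C)C)c12 | intermediate
10 | 4-bromobenzene-1,3-diol | Oc1ccc(Br)c(O)c1 | starting material
11 | 3-methylbut-2-enal | CC(C)=CC=O | starting material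
12 | 6-bromo-2,2-dimethyl-2H-chromen-7-ol | CC1(C)C=Cc2cc(Br)c(O)cc2O1 | intermediate
13 | [(6-bromo-2,2-dimethyl-2H-chromen-7-yl)oxy](tert-butyl)dimethylsilane | CC1(C)C=Cc2cc(Br)c(O[Si](C)(C)C(C)(C)C)cc2O1 | intermediate
14 | tert-butyl{[2,2-dimethyl-6-(4,4,5,5-tetramethyl-1,3,2-dioxaborolan-2-yl)-2H-chromen-7-yl]oxy}dimethylsilane | CC1(C)C=Cc2cc(B3OC(C)(C)C(C)(C)O3)c(O[Si](C)(C)C(C)(C)C)cc2O1 | intermediate
15 | 3-{7-[(tert-butyldimethylsilyl)oxy]-2,2-dimethyl-2H-chromen-6-yl}-6-(3-hydroxy-3-methylbutyl)-5,8-bis[(triisopropylsilyl)oxy]-4H-chromen-4-one | O=c1c(-c2cc3c(cc2O[Si](C)(C)C(C)(C)C)OC(C)(C)C=C3)coc2c(O[Si](C(C)C)(C(C)C)C(C)C)cc(CCC(C)(C)O)c(O[Si](C(C)C)(C(C)C)C(C)C)c12 | intermediate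
16 | 5,8-dihydroxy-6-(3-hydroxy-3-methylbutyl)-3-(7-hydroxy-2,2-dimethyl-2H-chromen-6-yl)-4H-chromen-4-one | CC(C)(O)CCc1cc(O)c2occ(-c3cc4c(cc3O)OC(C)(C)C=C4)c(=O)c2c1O | target

## Summary

**Total steps:** 12 (A/C fragment: steps 1–7; B/D fragment: steps 8–10; union and deprotection: steps 11–12).

**Longest linear sequence:** 9 steps (1 → 7, then 11, 12).

**Steps most likely to fail, with fallbacks:**

- **Step 1 (Elbs oxidation).** Risk: typically low yield, with over-oxidation of the hydroquinone product. Fallback: build the same acetophenone by directed ortho-lithiation instead of oxidation. Lithiate 1,2,4-trimethoxybenzene at C3 (n-BuLi), acylate with N-methoxy-N-methylacetamide to give 2,3,6-trimethoxyacetophenone, then demethylate fully with BBr3 to 2.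
- **Step 2 (differentiating the 2-OH from the 6-OH by sterics).** Risk: this selectivity has no direct precedent; if it is poor, the chromone would close in both directions. Fallback: fix the free OH by constitution instead. Lock O-2/O-3 of 2 as the catechol diphenylmethylene ketal (Ph2CCl2), silylate the remaining 6-OH, remove the ketal (H2, Pd/C), then mono-silylate the unchelated 3-OH to reach the same compound 3.
- **Step 8 (regiochemistry of chromenylation of 4-bromoresorcinol).** Risk: attack at C2 (between the OH groups) would give the 5-hydroxy isomers, and bis-annulation is possible. Fallback: replace the condensation with Friedel–Crafts acylation/oxa-Michael of 10 with 3-methylbut-2-enoic acid (MeSO3H/P2O5), which can only give 6-bromo-7-hydroxy-2,2-dimethylchroman-4-one. Then TBS protection, NaBH4 reduction and acid-catalysed dehydration give 13.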